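**Retrosynthetic overview** (octahydronaphthalene numbering: C1 bears the ester, C2 a methyl, C4a and C8a the angular methyls, C5 the side chain; ring A = C1–C4, C4a, C8a; ring B = C4a, C5–C8, C8a)
1. The glyceride is made last, by opening (R)-glycidyl acetate with the free acid. The homoprenyl chain comes from a C5 enol triflate and a Grignard reagent under iron catalysis.
2. Ring A is closed by an intramolecular vinylogous (1,6) Michael addition of the ester enolate carbon C1 to C8a of a cyclohexa-2,4-dienone.
3. Enabling feature: ring B has the substitution pattern of 2,3-dimethylphenol (sp2 C5 next to the methyl-bearing C4a and C8a). With C4a quaternary, this "phenol" is locked as its keto tautomer. Its C5=O activates C8a through C6=C7–C8=C8a, and C1 sits at the end of the four-carbon tether C4–C3–C2–C1 on C4a.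
4. The dienone comes from 2-iodocyclohexenone by Negishi coupling, catalytic asymmetric conjugate methylation with enolate methylation (sets C4a), and two dehydrogenations.
5. Ring B is present from the start and ring A is formed in the key step. C2 is bought with methyl hydrogen (R)-3-methylglutarate.

Key step: step 7

Assumption: in step 4 the antipode of the peptide phosphine ligand (available from L- or D-amino acids) is the one that delivers methyl to the C8a face drawn in 7.

Step 1
Reactants: 1 (3R)-5-methoxy-3-methyl-5-oxopentanoic acid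
Product: 2 methyl (3R)-5-hydroxy-3-methylpentanoate
Conditions: BH3·SMe2 (1.1 equiv), THF, 0 °C → rt; MeOH quench
Reagents that add atoms: none
Why: Borane reduces a free carboxylic acid much faster than an ester (chemoselective borane reduction), so only the acid terminus becomes CH2OH and the C2 stereocentre is untouched.

Step 2
Reactants: 2 methyl (3R)-5-hydroxy-3-methylpentanoate
Product: 3 methyl (3S)-5-iodo-3-methylpentanoate
Conditions: I2, PPh3, imidazole, CH2Cl2, 0 °C → rt
Reagents that add atoms: iodine, II
Why: Appel-type iodination of a primary alcohol through the alkoxyphosphonium salt is fast enough to forestall lactonisation; only the descriptor changes, not the geometry at the stereocentre.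

Step 3
Reactants: 3 methyl (3S)-5-iodo-3-methylpentanoate; 4 2-iodocyclohex-2-en-1-one
Product: 6 methyl (3R)-3-methyl-5-(6-oxocyclohex-1-en-1-yl)pentanoate, via alkylzinc iodide 5 (not isolated)
Conditions: Zn dust (activated by BrCH2CH2Br, Me3SiCl), THF, 40 °C; then 4, PdCl2(dppf) (3 mol %), THF, rt
Reagents that add atoms: none
Why: Negishi coupling of an ester-tolerant primary alkylzinc iodide with an α-iodoenone (oxidative addition to zerovalent palladium, transmetalation, reductive elimination) joins C4 to C4a and does not touch the remote stereocentre.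

Step 4
Reactants: 6 methyl (3R)-3-methyl-5-(6-oxocyclohex-1-en-1-yl)pentanoate
Product: 8 methyl (3R)-5-[(1S,2S)-1,2-dimethyl-6-oxocyclohexyl]-3-methylpentanoate, via methylzinc enolate 7 (not isolated)
Conditions: Me2Zn (3 equiv), (CuOTf)2·C6H6 (2.5 mol %), 2-(Ph2P)C6H4CH=N-Val-Phe-NH-n-Bu ligand (6 mol %), toluene, −30 → 0 °C; then MeI (10 equiv), HMPA, 0 °C → rt
Reagents that add atoms: dimethylzinc, C[Zn]C; iodomethane, CI
Why: Copper-catalysed asymmetric conjugate addition of a dialkylzinc to an α-substituted cyclic enone sets C8a under ligand control, and the regiodefined zinc enolate is methylated anti to the new C8a methyl (three-component conjugate addition–alkylation), which fixes the quaternary centre C4a.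

Step 5
Reactants: 8 methyl (3R)-5-[(1S,2S)-1,2-dimethyl-6-oxocyclohexyl]-3-methylpentanoate
Product: 10 methyl (3R)-5-[(1S,6S)-1,6-dimethyl-2-oxocyclohex-3-en-1-yl]-3-methylpentanoate, via lithium enolate 9 (not isolated)
Conditions: LiN(i-Pr)2 (1.05 equiv), THF, −78 °C; then PhS(Cl)=N-t-Bu (1.2 equiv), −78 °C
Reagents that add atoms: none
Why: The ketone can be enolised only towards C6 because C4a is quaternary, and the lithium enolate is dehydrogenated by the sulfinimidoyl chloride (Mukaiyama dehydrogenation) without touching ester or stereocentres.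

Step 6
Reactants: 10 methyl (3R)-5-[(1S,6S)-1,6-dimethyl-2-oxocyclohex-3-en-1-yl]-3-methylpentanoate
Product: 12 methyl (3R)-5-[(1S)-1,2-dimethyl-6-oxocyclohexa-2,4-dien-1-yl]-3-methylpentanoate, via silyl dienol ether 11 (not isolated)
Conditions: t-BuMe2SiOTf, Et3N, CH2Cl2, 0 °C; then DDQ (1.1 equiv), CH2Cl2, 0 °C → rt; used at once
Reagents that add atoms: none
Why: γ-Deprotonative silylation gives the linear dienol silyl ether and DDQ abstracts the tertiary allylic hydride at C8a, the reaction type of the 4,6-dehydrogenation of steroidal 3,5-dienol ethers; the auxiliary C8a centre is erased on purpose while C4a stays.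

Step 7
Reactants: 12 methyl (3R)-5-[(1S)-1,2-dimethyl-6-oxocyclohexa-2,4-dien-1-yl]-3-methylpentanoate
Product: 16 methyl (1S,2R,4aS,8aR)-2,4a,8a-trimethyl-5-oxo-1,2,3,4,4a,5,8,8a-octahydronaphthalene-1-carboxylate, via potassium ester enolate 13 (not isolated), via potassium dienolate 14 (not isolated), via unconjugated enone 15 (not isolated)
Conditions: KN(SiMe3)2 (1.05 equiv), THF, −78 → −20 °C; AcOH; then DBU (0.2 equiv), CH2Cl2, rt
Reagents that add atoms: none
Why: The dienone of 12 has no α-hydrogen (C4a quaternary, C6 sp2), so the base enolises the ester, and the enolate carbon C1 adds to the δ-carbon C8a of the C5=O/C6=C7/C8=C8a chain to give dienolate 14, whose α-protonation and DBU-mediated conjugation deliver enone 16. The closest known reaction type is the intramolecular 1,6-conjugate (vinylogous Michael) addition of stabilised carbanions or allylsilanes to linearly conjugated dienones, here applied to the blocked keto tautomer of a phenol. Ring A closes in a 6-(enolexo)-exo-trig mode through a chair in which the C2 methyl is equatorial. C8a is controlled by C4a, because the tether reaches only the dienone face that carries C4, so C1 and C4 end up cis and the two angular methyls cis (cis-decalin). C1 is set by the equatorial placement of the enolate unit (an axial ester would collide with C5) and is also the thermodynamic epimer, so any leakage can be corrected by base. The step needs 1,6- over 1,4- and 1,2-addition: C7 is out of reach of the tether (a bridged eight-membered ring) and aldol addition to the hindered C5 carbonyl is reversible, so the irreversible C1–C8a bond drains the equilibrium.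

Step 8
Reactants: 16 methyl (1S,2R,4aS,8aR)-2,4a,8a-trimethyl-5-oxo-1,2,3,4,4a,5,8,8a-octahydronaphthalene-1-carboxylate
Product: 18 methyl (1S,2R,4aS,8aR)-2,4a,8a-trimethyl-5-{[(trifluoromethyl)sulfonyl]oxy}-1,2,3,4,4a,7,8,8a-octahydronaphthalene-1-carboxylate, via lithium enolate 17 (not isolated)
Conditions: LiBH(s-Bu)3 (1.1 equiv), THF, −78 °C; then N-(5-chloropyridin-2-yl)bis(trifluoromethanesulfonimide), −78 °C → rt
Reagents that add atoms: N-(5-chloropyridin-2-yl)bis(trifluoromethanesulfonimide), FC(F)(F)S(=O)(=O)N(c1ccc(Cl)cn1)S(=O)(=O)C(F)(F)F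
Why: The bulky borohydride reduces a β-unsubstituted cyclohexenone with a hindered carbonyl in the 1,4 sense, and O-triflation of the regiodefined enolate (reductive enol triflate formation) places the C5=C6 double bond where the target has it.

Step 9
Reactants: 18 methyl (1S,2R,4aS,8aR)-2,4a,8a-trimethyl-5-{[(trifluoromethyl)sulfonyl]oxy}-1,2,3,4,4a,7,8,8a-octahydronaphthalene-1-carboxylate; 19 5-bromo-2-methylpent-2-ene
Product: 21 methyl (1S,2R,4aR,8aR)-2,4a,8a-trimethyl-5-(4-methylpent-3-en-1-yl)-1,2,3,4,4a,7,8,8a-octahydronaphthalene-1-carboxylate, via homoprenylmagnesium bromide 20 (not isolated)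
Conditions: 19, Mg, THF, rt; then 18, Fe(acac)3 (5 mol %), THF/NMP, −30 → 0 °C
Reagents that add atoms: none
Why: Iron-catalysed Kumada-type coupling of alkyl Grignard reagents with enol triflates is faster than attack on esters, all the more on the neopentyl-type C1 ester, and keeps the position of the ring double bond.

Step 10
Reactants: 21 methyl (1S,2R,4aR,8aR)-2,4a,8a-trimethyl-5-(4-methylpent-3-en-1-yl)-1,2,3,4,4a,7,8,8a-octahydronaphthalene-1-carboxylate
Product: 23 (1S,2R,4aR,8aR)-2,4a,8a-trimethyl-5-(4-methylpent-3-en-1-yl)-1,2,3,4,4a,7,8,8a-octahydronaphthalene-1-carboxylic acid, via sodium carboxylate 22 (not isolated)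
Conditions: EtSNa (5 equiv), DMF, 100 °C; then 1 M HCl
Reagents that add atoms: none
Why: Thiolate dealkylation is an SN2 attack at the O-methyl carbon, so the hindered acyl carbon is bypassed; the alkenes are inert and C1 already holds its thermodynamic configuration.

Step 11
Reactants: 24 (S)-glycidol
Product: 25 (R)-glycidyl acetate
Conditions: Ac2O, Et3N, DMAP (cat.), CH2Cl2, 0 °C
Reagents that add atoms: acetic anhydride, CC(=O)OC(C)=O
Why: DMAP-catalysed O-acetylation leaves the epoxide and its stereocentre untouched; only the descriptor changes.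

Step 12
Reactants: 23 (1S,2R,4aR,8aR)-2,4a,8a-trimethyl-5-(4-methylpent-3-en-1-yl)-1,2,3,4,4a,7,8,8a-octahydronaphthalene-1-carboxylic acid; 25 (R)-glycidyl acetate
Product: 26 (2S)-3-(acetyloxy)-2-hydroxypropyl (1S,2R,4aR,8aR)-2,4a,8a-trimethyl-5-(4-methylpent-3-en-1-yl)-1,2,3,4,4a,7,8,8a-octahydronaphthalene-1-carboxylate
Conditions: 25 (1.5 equiv), n-Bu4NBr (10 mol %), toluene, 85 °C
Reagents that add atoms: none
Why: Halide-catalysed opening of a terminal epoxide by a carboxylic acid, the standard entry to 1,3-diacylglycerols, occurs at the unsubstituted CH2, so the hindered acid reacts through its oxygen, the glycerol centre of 25 is retained and the secondary OH is set free.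

**Compound list**
1 | (3R)-5-methoxy-3-methyl-5-oxopentanoic acid (methyl hydrogen (R)-3-methylglutarate) | COC(=O)C[C@H](C)CC(=O)O | starting material
2 | methyl (3R)-5-hydroxy-3-methylpentanoate | COC(=O)C[C@H](C)CCO | intermediate
3 | methyl (3S)-5-iodo-3-methylpentanoate | COC(=O)C[C@H](C)CCI | intermediate
4 | 2-iodocyclohex-2-en-1-one | O=C1CCCC=C1I | starting material
5 | [(3S)-5-methoxy-3-methyl-5-oxopentyl]zinc iodide | COC(=O)C[C@H](C)CC[Zn]I | intermediate
6 | methyl (3R)-3-methyl-5-(6-oxocyclohex-1-en-1-yl)pentanoate | COC(=O)C[C@H](C)CCC1=CCCCC1=O | intermediate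
7 | methylzinc enolate of the (6S)-6-methylcyclohexenolate formed from 6 | COC(=O)C[C@H](C)CCC1=C(O[Zn]C)CCC[C@@H]1C | intermediate
8 | methyl (3R)-5-[(1S,2S)-1,2-dimethyl-6-oxocyclohexyl]-3-methylpentanoate | COC(=O)C[C@H](C)CC[C@]1(C)C(=O)CCC[C@@H]1C | intermediate
9 | lithium C5–C6 enolate of 8 | COC(=O)C[C@H](C)CC[C@]1(C)C([O-])=CCC[C@@H]1C.[Li+] | intermediate
10 | methyl (3R)-5-[(1S,6S)-1,6-dimethyl-2-oxocyclohex-3-en-1-yl]-3-methylpentanoate | COC(=O)C[C@H](C)CC[C@]1(C)C(=O)C=CC[C@@H]1C | intermediate
11 | tert-butyldimethylsilyl dienol ether of 10 | COC(=O)C[C@H](C)CC[C@]1(C)C(O[Si](C)(C)C(C)(C)C)=CC=C[C@@H]1C | intermediate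
12 | methyl (3R)-5-[(1S)-1,2-dimethyl-6-oxocyclohexa-2,4-dien-1-yl]-3-methylpentanoate | COC(=O)C[C@H](C)CC[C@]1(C)C(=O)C=CC=C1C | intermediate
13 | potassium ester enolate of 12 | COC([O-])=C[C@H](C)CC[C@]1(C)C(=O)C=CC=C1C.[K+] | intermediate
14 | potassium C5 dienolate of the cis-decalin | COC(=O)[C@H]1[C@H](C)CC[C@]2(C)C([O-])=CC=C[C@]12C.[K+] | intermediate
15 | unconjugated (C7=C8) isomer of 16 | COC(=O)[C@H]1[C@H](C)CC[C@]2(C)C(=O)CC=C[C@]12C | intermediate
16 | methyl (1S,2R,4aS,8aR)-2,4a,8a-trimethyl-5-oxo-1,2,3,4,4a,5,8,8a-octahydronaphthalene-1-carboxylate | COC(=O)[C@H]1[C@H](C)CC[C@]2(C)C(=O)C=CC[C@]12C | intermediate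
17 | lithium C5–C6 enolate from 16 | COC(=O)[C@H]1[C@H](C)CC[C@]2(C)C([O-])=CCC[C@]12C.[Li+] | intermediate
18 | methyl (1S,2R,4aS,8aR)-2,4a,8a-trimethyl-5-{[(trifluoromethyl)sulfonyl]oxy}-1,2,3,4,4a,7,8,8a-octahydronaphthalene-1-carboxylate | COC(=O)[C@H]1[C@H](C)CC[C@]2(C)C(OS(=O)(=O)C(F)(F)F)=CCC[C@]12C | intermediate
19 | 5-bromo-2-methylpent-2-ene | CC(C)=CCCBr | starting material
20 | (4-methylpent-3-en-1-yl)magnesium bromide | CC(C)=CCC[Mg]Br | intermediate
21 | methyl (1S,2R,4aR,8aR)-2,4a,8a-trimethyl-5-(4-methylpent-3-en-1-yl)-1,2,3,4,4a,7,8,8a-octahydronaphthalene-1-carboxylate | COC(=O)[C@H]1[C@H](C)CC[C@]2(C)C(CCC=C(C)C)=CCC[C@]12C | intermediate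
22 | sodium salt of 23 | [O-]C(=O)[C@H]1[C@H](C)CC[C@]2(C)C(CCC=C(C)C)=CCC[C@]12C.[Na+] | intermediate
23 | (1S,2R,4aR,8aR)-2,4a,8a-trimethyl-5-(4-methylpent-3-en-1-yl)-1,2,3,4,4a,7,8,8a-octahydronaphthalene-1-carboxylic acid | OC(=O)[C@H]1[C@H](C)CC[C@]2(C)C(CCC=C(C)C)=CCC[C@]12C | intermediate
24 | (S)-glycidol | OC[C@H]1CO1 | starting material
25 | (R)-glycidyl acetate | CC(=O)OC[C@H]1CO1 | intermediate
26 | (2S)-3-(acetyloxy)-2-hydroxypropyl (1S,2R,4aR,8aR)-2,4a,8a-trimethyl-5-(4-methylpent-3-en-1-yl)-1,2,3,4,4a,7,8,8a-octahydronaphthalene-1-carboxylate | CC(=O)OC[C@H](O)COC(=O)[C@H]1[C@H](C)CC[C@]2(C)C(CCC=C(C)C)=CCC[C@]12C | target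

**Step count**
- Total steps: 12
- Longest linear sequence: 11 (steps 1–10 and 12)

**Steps most likely to fail**

**Step 7.** Proton transfer from the vinylogous C8a methyl (trienolate formation), amide addition to the dienone, or Diels–Alder dimerisation of the dienone may outrun ring closure.

Fallback (sets out from 3, returns at 16): the order of events at ring B is inverted, so that the ring closes on a plain enone and the C4a methyl comes last. The zinc reagent made from 3 is coupled (PdCl2(dppf)) with commercial 2-iodo-3-methylcyclohex-2-en-1-one to give methyl (3R)-3-methyl-5-(2-methyl-6-oxocyclohex-1-en-1-yl)pentanoate F1. Equilibrating t-BuOK in t-BuOH/THF then closes ring A by an ordinary intramolecular Michael addition. The equatorial C2 methyl avoids a 1,3-diaxial clash with the C8a methyl, and the product is methyl (1S,2R,8aS)-2,8a-dimethyl-5-oxodecahydronaphthalene-1-carboxylate F2. LiN(i-Pr)2 followed by PhS(Cl)=N-t-Bu gives methyl (1S,2R,8aS)-2,8a-dimethyl-5-oxo-1,2,3,4,4a,5,8,8a-octahydronaphthalene-1-carboxylate F3. LiN(i-Pr)2/MeI then methylates the cross-conjugated enolate at C4a on the face away from C1, following the known cis preference of ring-fusion enolates, and gives 16.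

**Step 6.** Over-oxidation, an acid-induced dienone–phenol 1,2-shift, or dimerisation may occur during the hydride abstraction.

Fallback (sets out from 10, returns at 12): Wohl–Ziegler bromination (NBS, AIBN, PhCF3, reflux) at the γ-carbon C8 gives methyl (3R)-5-[(1S,6R)-5-bromo-1,6-dimethyl-2-oxocyclohex-3-en-1-yl]-3-methylpentanoate F4. DBU in toluene removes HBr through the C8a hydrogen and gives 12.

**Step 4.** Facial selectivity of methyl transfer may be poor on an enone with a long α-chain. C-methylation of the tetrasubstituted zinc enolate may also be slow enough to allow proton exchange.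

Fallback (sets out from 3, returns at 8): the chiral pool replaces catalysis. Commercial (S)-(−)-pulegone is deprotonated at its free α-CH2 (LiN(i-Pr)2, THF/DMPU) and alkylated with 3 to give methyl (3R)-3-methyl-5-[(2S)-2-methyl-6-oxo-5-(propan-2-ylidene)cyclohexyl]pentanoate F5. A second LiN(i-Pr)2/MeI round brings methyl in anti to the resident ring methyl and gives methyl (3R)-5-[(1S,2S)-1,2-dimethyl-6-oxo-5-(propan-2-ylidene)cyclohexyl]-3-methylpentanoate F6. Retro-aldol cleavage of the isopropylidene blocking group (HCl, aqueous MeOH, reflux) gives 8.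

**Further compounds**
F1 | step 7 | methyl (3R)-3-methyl-5-(2-methyl-6-oxocyclohex-1-en-1-yl)pentanoate | COC(=O)C[C@H](C)CCC1=C(C)CCCC1=O
F2 | step 7 | methyl (1S,2R,8aS)-2,8a-dimethyl-5-oxodecahydronaphthalene-1-carboxylate (C4a epimers) | COC(=O)[C@H]1[C@H](C)CCC2C(=O)CCC[C@]12C
F3 | step 7 | methyl (1S,2R,8aS)-2,8a-dimethyl-5-oxo-1,2,3,4,4a,5,8,8a-octahydronaphthalene-1-carboxylate (C4a epimers) | COC(=O)[C@H]1[C@H](C)CCC2C(=O)C=CC[C@]12C
F4 | step 6 | methyl (3R)-5-[(1S,6R)-5-bromo-1,6-dimethyl-2-oxocyclohex-3-en-1-yl]-3-methylpentanoate (bromide epimers) | COC(=O)C[C@H](C)CC[C@]1(C)C(=O)C=CC(Br)[C@@H]1C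
F5 | step 4 | methyl (3R)-3-methyl-5-[(2S)-2-methyl-6-oxo-5-(propan-2-ylidene)cyclohexyl]pentanoate (C1 epimers of the ring) | COC(=O)C[C@H](C)CCC1C(=O)C(=C(C)C)CC[C@@H]1C
F6 | step 4 | methyl (3R)-5-[(1S,2S)-1,2-dimethyl-6-oxo-5-(propan-2-ylidene)cyclohexyl]-3-methylpentanoate | COC(=O)C[C@H](C)CC[C@]1(C)C(=O)C(=C(C)C)CC[C@@H]1C
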